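**Retrosynthetic overview**

1. Backwards: acetate ← primary alcohol ← Tamao–Fleming oxidation of a silylmethyl group on C13; cyclic ether ← eight-membered lactone ← Baeyer–Villiger insertion of oxygen between C8 and C15 of a cycloheptanone; C16 ← conjugate addition to the C13=C14 enone.
2. Enabling feature: the ring oxygen lies between the quaternary C8 and C15, so the oxocane (O, C8, C9, C11, C12, C13, C14, C15) is the ring-expanded form of a cycloheptanone (C8, C9, C11, C12, C13, C14, C15). In it C8 is the α- and C13 the β-carbon of the C15 carbonyl, i.e. the two ends of a 2-silyloxy-1,3-diene C8=C15(OSi)–C14=C13, and the three carbons C9–C11–C12 between them are an allene.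
3. Key disconnection: a gold-catalysed intramolecular (4+3) cycloaddition of this diene (arm on C5) with the allene (on C10) makes C8–C9 and C12–C13 together and closes ring B and the seven-membered ring on a monocyclic ring A precursor.
4. Precursor: ring A from 4,4-dimethylcyclohex-2-enone; C5 by catalytic asymmetric conjugate addition, C10 relayed from it by a reductive aldol, the allene by hydrogenolysis of a propargylic carbonate, the diene by silylation of a vinyl ketone.
5. Ring order: ring A (bought) → ring B and the seven-membered carbocycle (step 13) → oxocane by oxygen insertion (step 17). C8 is set in the key step, C9 by hydrogenation (step 14), C13 by catalyst control (step 16).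

Key step: step 13

Remark: locants are those of the labdane skeleton (ring A = C1–C5 and C10; ring B = C5–C10; C17 = methyl on C8; C20 = methyl on C10; C16 = acetoxymethyl carbon; β = the face of the C10 methyl). The side-chain carbon that becomes C8 is carried as an epimer mixture up to 18 and is erased in step 12. Compounds 1, 5 and 10 are taken as commercial (10 freshly distilled).

**Step 1**
Reactants: 1 ethyl 4-bromo-2-methylbutanoate (racemic)
Product: 2 ethyl 4-iodo-2-methylbutanoate (racemic)
Conditions: NaI, acetone, reflux
Reagents that add atoms: sodium iodide, [Na+].[I-]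
Why: Finkelstein halide exchange (SN2 at a primary carbon) should be driven by precipitation of NaBr and gives the iodide needed for zinc insertion.

**Step 2**
Reactants: 2 ethyl 4-iodo-2-methylbutanoate
Product: 4 (4-ethoxy-3-methyl-4-oxobutyl)[(trimethylsilyl)methyl]zinc (used as a toluene solution), via alkylzinc iodide 3 (not isolated)
Conditions: Zn dust (activated with BrCH2CH2Br and Me3SiCl, cat.), THF, 40 °C; then Me3SiCH2Li (pentane), −78 °C to −30 °C; solvents removed in vacuo, toluene, LiI filtered off
Reagents that add atoms: zinc, [Zn]; (trimethylsilyl)methyllithium, [Li]C[Si](C)(C)C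
Why: oxidative insertion of activated zinc into the primary carbon–iodine bond tolerates the ester, and lithium-to-zinc transmetalation at low temperature (faster than attack on the ester) should give the mixed diorganozinc, in which the (trimethylsilyl)methyl group is a non-transferable ligand, so one alkyl iodide supplies one transferable alkyl group.

**Step 3**
Reactants: 5 4,4-dimethylcyclohex-2-en-1-one; 4 (4-ethoxy-3-methyl-4-oxobutyl)[(trimethylsilyl)methyl]zinc
Product: 7 ethyl 4-{2-[(dimethylamino)methyl]-6,6-dimethyl-3-oxocyclohexyl}-2-methylbutanoate (ring substituents trans; C5 as in the target), via zinc enolate 6 (not isolated)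
Conditions: Cu(OTf)2 (3 mol %), (S,R,R)-phosphoramidite from (S)-BINOL and bis[(R)-1-phenylethyl]amine (6 mol %), toluene, −30 °C; then CH2=NMe2+ I−, THF, −30 °C to rt
Reagents that add atoms: N,N-dimethylmethyleneiminium iodide (Eschenmoser's salt), C=[N+](C)C.[I-]
Why: copper-catalysed asymmetric conjugate addition of a diorganozinc to a cyclic enone, in which the primary alkyl group should be transferred in preference to the (trimethylsilyl)methyl group, sets C5 by catalyst control (same facial sense as known for cyclohex-2-enone with this ligand), and the regiodefined zinc enolate is trapped at C10 in a Mannich reaction anti to the new C5 substituent.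

**Step 4**
Reactants: 7 Mannich base
Product: 9 ethyl 4-(6,6-dimethyl-2-methylidene-3-oxocyclohexyl)-2-methylbutanoate, via methiodide 8 (not isolated)
Conditions: MeI, Et2O, rt; then NaHCO3 (aq), CH2Cl2, rt
Reagents that add atoms: none
Why: quaternisation and E1cB elimination of the β-amino ketone should give the α-methylene ketone, whose exocyclic CH2 becomes the C10 methyl group (C20).

**Step 5**
Reactants: 9 α-methylene ketone; 10 propynal
Product: 12 ethyl 4-[2-(1-hydroxyprop-2-ynyl)-2,6,6-trimethyl-3-oxocyclohexyl]-2-methylbutanoate (C10 methyl cis and C9 chain trans to the C5 side chain; carbinol epimers), via lithium enolate 11 (not isolated)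
Conditions: LiBH(s-Bu)3, THF, −78 °C; then 10, −78 °C; AcOH quench at −78 °C
Reagents that add atoms: none
Why: 1,4-hydride addition to the exocyclic enone gives the C10 enolate regiospecifically, and the aldol addition should occur anti to the C5 side chain (the other face is blocked by that chain or by the syn-axial C4 methyl in either half-chair), so the quaternary C10 is relayed from C5.

**Step 6**
Reactants: 12 aldol adduct
Product: 13 methyl carbonate of 12
Conditions: ClCO2Me, pyridine, DMAP (cat.), CH2Cl2, 0 °C
Reagents that add atoms: methyl chloroformate, COC(Cl)=O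
Why: O-acylation of the secondary propargylic alcohol installs the leaving group for allene formation and blocks retro-aldol cleavage.

**Step 7**
Reactants: 13 propargylic carbonate
Product: 14 ethyl 2-methyl-4-[2,6,6-trimethyl-3-oxo-2-(propa-1,2-dienyl)cyclohexyl]butanoate
Conditions: Pd2(dba)3·CHCl3 (2.5 mol %), PBu3 (10 mol %), HCO2NH4, THF, rt
Reagents that add atoms: none
Why: palladium-catalysed hydrogenolysis of a propargylic carbonate with formate (oxidative addition of zerovalent palladium to an allenylpalladium species, decarboxylation of formate, reductive elimination) should give the terminal allene C9=C11=C12 on the quaternary C10.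

**Step 8**
Reactants: 14 allenyl ketone
Product: 15 ethyl 4-[3-hydroxy-2,6,6-trimethyl-2-(propa-1,2-dienyl)cyclohexyl]-2-methylbutanoate (C1 carbinol epimers)
Conditions: NaBH4, MeOH, 0 °C
Reagents that add atoms: none
Why: hydride reduction of the ring ketone should be chemoselective over ester and allene, and the new carbinol centre is removed in step 9.

**Step 9**
Reactants: 15 alcohol
Product: 16 ethyl 2-methyl-4-[2,6,6-trimethyl-2-(propa-1,2-dienyl)cyclohex-3-enyl]butanoate (C1=C2 alkene)
Conditions: Burgess reagent (MeO2CN−SO2N+Et3), benzene, 50 °C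
Reagents that add atoms: none
Why: Burgess dehydration (syn-elimination of the sulfamate) can only occur towards C2 because C10 is quaternary, so the ring oxygen leaves as an alkene that is hydrogenated in step 14.

**Step 10**
Reactants: 16 ester
Product: 17 N-methoxy-N,2-dimethyl-4-[2,6,6-trimethyl-2-(propa-1,2-dienyl)cyclohex-3-enyl]butanamide
Conditions: MeNH(OMe)·HCl, i-PrMgCl, THF, −20 °C
Reagents that add atoms: N,O-dimethylhydroxylamine hydrochloride, CNOC.Cl
Why: aminolysis of the ethyl ester by the chloromagnesium amide gives the Weinreb amide, which allows clean mono-addition of a vinyl nucleophile.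

**Step 11**
Reactants: 17 Weinreb amide
Product: 18 4-methyl-6-[2,6,6-trimethyl-2-(propa-1,2-dienyl)cyclohex-3-enyl]hex-1-en-3-one
Conditions: CH2=CHMgBr, THF, 0 °C; inverse quench into cold 1 M HCl
Reagents that add atoms: vinylmagnesium bromide, C=C[Mg]Br
Why: Weinreb ketone synthesis, in which the stable magnesium chelate prevents over-addition and the acidic inverse quench avoids aza-Michael addition of the released amine.

**Step 12**
Reactants: 18 vinyl ketone
Product: 19 tert-butyldimethylsilyl dienol ether C13H2=C14H–C15(OTBS)=C8(CH3)–C7 (E/Z mixture at C8=C15)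
Conditions: TBSOTf, Et3N, CH2Cl2, 0 °C
Reagents that add atoms: tert-butyldimethylsilyl trifluoromethanesulfonate, CC(C)(C)[Si](C)(C)OS(=O)(=O)C(F)(F)F
Why: soft enolisation of the vinyl ketone at its only α'-position (C8) gives the cross-conjugated 2-silyloxy-1,3-diene and makes C8 planar, so both side-chain epimers converge.

**Step 13 (key step)**
Reactants: 19 allene-tethered silyloxydiene
Product: 21 tricyclic ketone (C15 ketone on C8; C9=C11 and C1=C2 alkenes; 5α-H, 8β-methyl, 10β-methyl), via silyl enol ether 20 (not isolated)
Conditions: (IPr)AuCl (5 mol %; IPr = 1,3-bis(2,6-diisopropylphenyl)imidazol-2-ylidene), AgSbF6 (5 mol %), CH2Cl2, 4 Å MS, −20 °C to rt; then 1 M HCl (aq), THF, 0 °C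
Reagents that add atoms: none
Why: The cationic gold complex activates the allene as a gold-bound allyl cation; the nucleophilic diene terminus C8 bonds to the proximal allene carbon C9 and the distal carbon C12 bonds to the diene terminus C13 in an asynchronous (4+3) cycloaddition, the cycloheptenyl gold carbene at C11 collapses by 1,2-hydride shift from C9 to give the C9=C11 alkene and free the catalyst, and acid then hydrolyses silyl enol ether 20. The closest known reaction type is the gold- or platinum-catalysed intramolecular (4+3) cycloaddition of allene-tethered 1,3-dienes to bicyclic cycloheptadienes. Ring B closes as a six-membered ring through the four-atom tether C7–C6–C5–C10 (bond C8–C9, chair-like), and the seven-membered ring closes through C12–C13 as the (4+3) ring, a 7-endo attack of the vinylgold carbon on the silyloxyallyl cation if the process is stepwise. The one stereocentre created and kept is the quaternary C8: in the chair fixed by C5 and C10 the bulky silyloxydiene should sit equatorial and the C8 methyl axial, syn to the C10 methyl, as in the target; C9 becomes planar here and is set in step 14. The step needs (4+3) rather than (4+2) selectivity and ring closure rather than protodeauration after the first bond: the strongly donating carbene ligand favours the carbene pathway, the polarity is matched (C8 nucleophilic and C13 electrophilic in the diene, C9 electrophilic and C12 nucleophilic in the gold–allyl unit), and the tether length allows only C8–C9 as the first bond.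

**Step 14**
Reactants: 21 tricyclic dienyl ketone
Product: 22 saturated tricyclic ketone (5α-H, 8β-methyl, 9α-H, 10β-methyl)
Conditions: H2 (4 bar), [Ir(cod)(PCy3)(py)]PF6 (5 mol %), CH2Cl2, rt
Reagents that add atoms: none
Why: homogeneous iridium-catalysed hydrogenation saturates both alkenes, and at the hindered C9=C11 alkene hydrogen should be delivered to the α-face because the β-face is shielded by the axial C8 and C10 methyl groups and the C15 carbonyl can direct the catalyst, which sets C9.

**Step 15**
Reactants: 22 saturated ketone
Product: 23 cycloheptenone (C13=C14 conjugated to the C15 ketone)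
Conditions: IBX, 4-methoxypyridine N-oxide, DMSO, rt
Reagents that add atoms: none
Why: IBX dehydrogenation of a ketone through its enol is regiospecific here because only C14 can enolise (C8 is quaternary).

**Step 16**
Reactants: 23 cycloheptenone
Product: 24 13-[(dimethylphenylsilyl)methyl] ketone (C16 syn to the C8 methyl)
Conditions: PhMe2SiCH2MgCl, CuBr·SMe2 (5 mol %), Josiphos [1-{2-(diphenylphosphino)ferrocenyl}ethyldicyclohexylphosphine] (6 mol %, one antipode), t-BuOMe, −78 °C; NH4Cl (aq)
Reagents that add atoms: [(dimethylphenylsilyl)methyl]magnesium chloride, C[Si](C)(C[Mg]Cl)c1ccccc1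
Why: copper-catalysed asymmetric conjugate addition of a Grignard reagent to a cyclic enone introduces C16 as a masked hydroxymethyl group and sets C13 by catalyst control (addition to the face of C13 syn to the C8 methyl; the ligand antipode is chosen for this sense).

**Step 17**
Reactants: 24 ketone
Product: 25 eight-membered lactone (O between C8 and C15)
Conditions: mCPBA, NaHCO3, CH2Cl2, rt
Reagents that add atoms: 3-chloroperbenzoic acid, OOC(=O)c1cccc(Cl)c1
Why: Baeyer–Villiger oxidation, in which the quaternary C8 migrates in preference to the C14 methylene and with retention, so the oxygen enters exactly where the oxocane needs it.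

**Step 18**
Reactants: 25 lactone
Product: 27 lactol acetate (C15 epimers), via aluminium lactolate 26 (not isolated)
Conditions: i-Bu2AlH, CH2Cl2, −78 °C; then Ac2O, pyridine, DMAP, −78 °C to 0 °C
Reagents that add atoms: acetic anhydride, CC(=O)OC(C)=O
Why: reductive acetylation, in which acylation of the aluminium hemiacetal in the flask prevents opening of the eight-membered lactol to the hydroxy aldehyde.

**Step 19**
Reactants: 27 lactol acetate
Product: 28 oxocane carrying the silylmethyl group on C13
Conditions: Et3SiH, BF3·OEt2, CH2Cl2, −78 °C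
Reagents that add atoms: none
Why: ionisation of the α-acetoxy ether to the cyclic oxocarbenium ion and hydride transfer from the silane (ionic reduction) should give the cyclic ether without touching the tertiary C8–O bond at low temperature.

**Step 20**
Reactants: 28 silane
Product: 29 primary alcohol (8,15-epoxylabdan-16-ol)
Conditions: KBr, AcOOH, NaOAc, AcOH, rt
Reagents that add atoms: peracetic acid, CC(=O)OO
Why: Tamao–Fleming oxidation (ipso-bromodesilylation of the phenyl group, then peracid-induced carbon-to-oxygen shift with retention) converts the C16–Si bond into C16–OH under buffered conditions.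

**Step 21**
Reactants: 29 alcohol
Product: 30 (5S,8R,9R,10S,13R)-8,15-epoxylabdan-16-yl acetate (target)
Conditions: Ac2O, pyridine, DMAP (cat.), CH2Cl2, rt
Reagents that add atoms: acetic anhydride, CC(=O)OC(C)=O
Why: acylation of the unhindered primary alcohol (nucleophilic catalysis by DMAP) gives the acetate.

**Compound list**

1 | ethyl 4-bromo-2-methylbutanoate (racemic) | CCOC(=O)C(C)CCBr | starting material
2 | ethyl 4-iodo-2-methylbutanoate (racemic) | CCOC(=O)C(C)CCI | intermediate
3 | (4-ethoxy-3-methyl-4-oxobutyl)zinc iodide | CCOC(=O)C(C)CC[Zn]I | intermediate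
4 | (4-ethoxy-3-methyl-4-oxobutyl)[(trimethylsilyl)methyl]zinc | CCOC(=O)C(C)CC[Zn]C[Si](C)(C)C | intermediate
5 | 4,4-dimethylcyclohex-2-en-1-one | CC1(C)CCC(=O)C=C1 | starting material
6 | [(trimethylsilyl)methyl]zinc enolate of the conjugate adduct (enolate C1=C10) | CCOC(=O)C(C)CC[C@H]1C(C)(C)CCC(O[Zn]C[Si](C)(C)C)=C1 | intermediate
7 | ethyl 4-{2-[(dimethylamino)methyl]-6,6-dimethyl-3-oxocyclohexyl}-2-methylbutanoate (trans) | CCOC(=O)C(C)CC[C@H]1C(C)(C)CCC(=O)[C@@H]1CN(C)C | intermediate
8 | trimethylammonium iodide of 7 | CCOC(=O)C(C)CC[C@H]1C(C)(C)CCC(=O)[C@@H]1C[N+](C)(C)C.[I-] | intermediate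
9 | ethyl 4-(6,6-dimethyl-2-methylidene-3-oxocyclohexyl)-2-methylbutanoate | CCOC(=O)C(C)CC[C@H]1C(C)(C)CCC(=O)C1=C | intermediate
10 | propynal | C#CC=O | starting material
11 | lithium enolate (C1=C10, methyl on C10) | CCOC(=O)C(C)CC[C@H]1C(C)(C)CCC(O[Li])=C1C | intermediate
12 | ethyl 4-[2-(1-hydroxyprop-2-ynyl)-2,6,6-trimethyl-3-oxocyclohexyl]-2-methylbutanoate | CCOC(=O)C(C)CC[C@H]1C(C)(C)CCC(=O)[C@]1(C)C(O)C#C | intermediate
13 | methyl carbonate of 12 | CCOC(=O)C(C)CC[C@H]1C(C)(C)CCC(=O)[C@]1(C)C(OC(=O)OC)C#C | intermediate
14 | ethyl 2-methyl-4-[2,6,6-trimethyl-3-oxo-2-(propa-1,2-dienyl)cyclohexyl]butanoate | CCOC(=O)C(C)CC[C@H]1C(C)(C)CCC(=O)[C@]1(C)C=C=C | intermediate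
15 | ethyl 4-[3-hydroxy-2,6,6-trimethyl-2-(propa-1,2-dienyl)cyclohexyl]-2-methylbutanoate | CCOC(=O)C(C)CC[C@H]1C(C)(C)CCC(O)[C@]1(C)C=C=C | intermediate
16 | ethyl 2-methyl-4-[2,6,6-trimethyl-2-(propa-1,2-dienyl)cyclohex-3-enyl]butanoate | CCOC(=O)C(C)CC[C@H]1C(C)(C)CC=C[C@]1(C)C=C=C | intermediate
17 | N-methoxy-N,2-dimethyl-4-[2,6,6-trimethyl-2-(propa-1,2-dienyl)cyclohex-3-enyl]butanamide | CON(C)C(=O)C(C)CC[C@H]1C(C)(C)CC=C[C@]1(C)C=C=C | intermediate
18 | 4-methyl-6-[2,6,6-trimethyl-2-(propa-1,2-dienyl)cyclohex-3-enyl]hex-1-en-3-one | C=CC(=O)C(C)CC[C@H]1C(C)(C)CC=C[C@]1(C)C=C=C | intermediate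
19 | 2-silyloxydiene with allene on C10 (key-step precursor) | C=CC(O[Si](C)(C)C(C)(C)C)=C(C)CC[C@H]1C(C)(C)CC=C[C@]1(C)C=C=C | intermediate
20 | tricyclic silyl enol ether (C14=C15, C9=C11, C1=C2) | C1C=C(O[Si](C)(C)C(C)(C)C)[C@]2(C)CC[C@H]3C(C)(C)CC=C[C@]3(C)C2=CC1 | intermediate
21 | tricyclic ketone (C15=O on C8; C9=C11, C1=C2) | C1CC(=O)[C@]2(C)CC[C@H]3C(C)(C)CC=C[C@]3(C)C2=CC1 | intermediate
22 | saturated tricyclic ketone (5α-H, 8β-Me, 9α-H, 10β-Me) | C1CC(=O)[C@]2(C)CC[C@H]3C(C)(C)CCC[C@]3(C)[C@H]2CC1 | intermediate
23 | tricyclic cycloheptenone (C13=C14) | C1=CC(=O)[C@]2(C)CC[C@H]3C(C)(C)CCC[C@]3(C)[C@H]2CC1 | intermediate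
24 | 13-[(dimethylphenylsilyl)methyl] ketone | C[Si](C)(c4ccccc4)C[C@H]1CC(=O)[C@]2(C)CC[C@H]3C(C)(C)CCC[C@]3(C)[C@H]2CC1 | intermediate
25 | eight-membered lactone (8,15-olide) | C[Si](C)(c4ccccc4)C[C@H]1CC(=O)O[C@]2(C)CC[C@H]3C(C)(C)CCC[C@]3(C)[C@H]2CC1 | intermediate
26 | diisobutylaluminium lactolate | C[Si](C)(c4ccccc4)C[C@H]1CC(O[Al](CC(C)C)CC(C)C)O[C@]2(C)CC[C@H]3C(C)(C)CCC[C@]3(C)[C@H]2CC1 | intermediate
27 | lactol acetate (C15 epimers) | C[Si](C)(c4ccccc4)C[C@H]1CC(OC(C)=O)O[C@]2(C)CC[C@H]3C(C)(C)CCC[C@]3(C)[C@H]2CC1 | intermediate
28 | 16-(dimethylphenylsilyl)-8,15-epoxylabdane | C[Si](C)(c4ccccc4)C[C@H]1CCO[C@]2(C)CC[C@H]3C(C)(C)CCC[C@]3(C)[C@H]2CC1 | intermediate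
29 | 8,15-epoxylabdan-16-ol | OC[C@H]1CCO[C@]2(C)CC[C@H]3C(C)(C)CCC[C@]3(C)[C@H]2CC1 | intermediate
30 | (5S,8R,9R,10S,13R)-8,15-epoxylabdan-16-yl acetate | CC(=O)OC[C@H]1CCO[C@]2(C)CC[C@H]3C(C)(C)CCC[C@]3(C)[C@H]2CC1 | target

**Step count and risks**

Total steps: 21. Longest linear sequence: 21 steps (from 1; 19 from 5).

Steps most likely to fail, riskiest first:

Step 13. The gold sequence may stop after the first C–C bond by protodeauration, may divert to a (4+2) product by ring contraction of the carbene, or may show low facial selectivity at C8. The fallback uses known chemistry in separate steps and sets out from 19. Gold-catalysed addition of the silyl enol ether to the allene in the presence of methanol [(Ph3P)AuCl, AgOTf, CH2Cl2–MeOH, rt] stops on purpose after the C8–C9 bond and gives the bicyclic vinyl ketone carrying a vinyl group on C9 F1. Copper-mediated 1,4-addition of a vinyl group (CH2=CHMgBr, CuBr·SMe2, Me3SiCl, THF, −78 °C, then dilute HCl) gives the but-3-enyl ketone F2, in which the carbon bonded to C13 takes the place of C12. Ring-closing metathesis with the second-generation Grubbs catalyst (CH2Cl2, 40 °C) closes the seven-membered ring to cycloheptenone F3. Hydrogenation of F3 (H2, Pd/C, EtOAc) comes back to the route at 22.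

Step 16. Facial selectivity may be poor if the substrate bias opposes the catalyst, and 1,2-addition may compete. The fallback sets out from 23 and makes C13 by hydride delivery in a stereoconvergent way. Achiral copper-catalysed 1,4-addition of the same Grignard reagent with Me3SiCl trapping (CuI cat., THF, −78 °C) gives the trimethylsilyl enol ether F4 as a C13 epimer mixture. Saegusa–Ito oxidation [Pd(OAc)2, MeCN, rt] gives the 13-substituted enone F5, in which C13 is planar. Copper hydride asymmetric conjugate reduction [Cu(OAc)2·H2O, (R)-DTBM-SEGPHOS, (EtO)2MeSiH, t-BuOH, toluene; ligand antipode chosen for the required face] then sets C13 and comes back to the route at 24.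

Step 14. Reduction of the trisubstituted alkene between two quaternary carbons may be slow or incomplete, or hydrogen may be delivered from the wrong face. The fallback sets out from 21. Hydrogenation over Pd/C (EtOAc, rt) should reduce only the ring A alkene and give the C9=C11 ketone F6. Radical hydrogen-atom-transfer hydrogenation [Mn(dpm)3, PhSiH3, t-BuOOH, i-PrOH, rt] then reduces the hindered alkene through the tertiary C9 radical under thermodynamic control, which favours the trans ring fusion, and comes back to the route at 22.

**Further compounds**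

F1 | step 13 | bicyclic vinyl ketone (ring B closed; propenoyl and methyl on C8, vinyl on C9) | C=CC(=O)[C@]1(C)CC[C@H]2C(C)(C)CC=C[C@]2(C)[C@H]1C=C
F2 | step 13 | but-3-enyl ketone (pent-4-enoyl on C8, vinyl on C9) | C=CCCC(=O)[C@]1(C)CC[C@H]2C(C)(C)CC=C[C@]2(C)[C@H]1C=C
F3 | step 13 | tricyclic cycloheptenone (C11=C12, C1=C2; 9α-H) | C1CC(=O)[C@]2(C)CC[C@H]3C(C)(C)CC=C[C@]3(C)[C@H]2C=C1
F4 | step 16 | trimethylsilyl enol ether of the 13-silylmethyl ketone (C13 epimers) | C[Si](C)(c4ccccc4)CC1C=C(O[Si](C)(C)C)[C@]2(C)CC[C@H]3C(C)(C)CCC[C@]3(C)[C@H]2CC1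
F5 | step 16 | 13-[(dimethylphenylsilyl)methyl]cycloheptenone (C13=C14) | C[Si](C)(c4ccccc4)CC1=CC(=O)[C@]2(C)CC[C@H]3C(C)(C)CCC[C@]3(C)[C@H]2CC1
F6 | step 14 | tricyclic ketone with saturated ring A and C9=C11 alkene | C1CC(=O)[C@]2(C)CC[C@H]3C(C)(C)CCC[C@]3(C)C2=CC1
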